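Labdane numbering is used throughout: ring A is C1–C5/C10 (gem-dimethyl on C4, methyl on C10), ring B is C5–C10, the cyclobutane is C8–C9–C14–C15 and the cyclopentane is C9–C11–C12–C13–C14. "α" is the face of ring B opposite the C10 methyl.

Assumption: the SMILES is read as 5α-H, 10β-Me, 8β-Me, cyclobutane on the α face, C13 hydroxyl anti to the cyclobutane (13S), and C6 acetoxy β, cis to the C10 methyl (6S); the route is built for this isomer.

## Analysis of the target

The target is a tetracycle: a trans-fused decalin (rings A and B) whose C8–C9 bond is also one side of a cyclobutane, which in turn shares its C9–C14 bond with a cyclopentane. C9 is therefore common to three rings, and C8, C9 and C10 are three contiguous fully substituted carbons. There are seven stereocentres (C5, C6, C8, C9, C10, C13, C14). C5/C10 are the usual labdane pair, C8/C9/C14 are locked together by the two cis ring fusions, and C13 is a tertiary carbinol three bonds from C10 with no ring to relay information to it. The 6β-acetoxy group sits on the face that carries the C4β, C8 and C10 methyl groups, so it is the more hindered epimer and cannot be installed by attack of an oxygen electrophile on the open face. Sensitive groups are the α-acetoxy ketone (epimerisation at C6, acyl shift), the tertiary alcohol and the cyclobutane next to C7, which forbids cationic chemistry at C7. The feature the route rests on is that cyclopentane plus cyclobutane sharing C9–C14 are the valence isomer of a cyclohepta-1,3-diene C9=C8–C15=C14 bridged by C11–C12–C13. One bond, C9–C14, made by electrocyclisation, gives both small rings and leaves a cyclobutene C8=C15 as the handle for closing ring B at C8.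

## Retrosynthetic reasoning

C6 and the silyl group. The target 33 is traced to the acetoxy silyl enol ether 31, cutting the C6–H bond. Because reagents reach C6 from the α face, only a hydrogen delivered there leaves the acetate β; an oxygen electrophile would end up α. 31 comes from ketone 28 through the α-acetoxy ketone 30, whose C6 configuration is irrelevant.

Ring B, bond C7–C8. Ketone 28 is opened to aldehyde 26 via alcohol 27. The bond is cut here because the strained trisubstituted cyclobutene of 26 gives a tertiary radical at C8 on hydrogen-atom transfer, and the tether from C10 can deliver the aldehyde only to the face cis to C10. That sets the last quaternary centre without cationic intermediates.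

Bond C9–C14 (key). Bicycle 25, the acetal of 26, is the photoisomer of cycloheptadiene 24. Cutting this one bond removes two rings and two stereocentres, and the forward reaction is unimolecular, so the congestion around C9/C10 costs nothing. The forward step has to choose the face of the diene; C13 is the only nearby control element.

The diene, bonds C14=C15 and C8–C9. Diene 24 goes back to cycloheptenol 23 (dehydration across C8–C9), then to the acyclic diene 22 (ring-closing metathesis at C14=C15), then to ketone 19 and crotyl bromide 20. Crotyl brings C8, its methyl and C15 in one addition to a hindered ketone, and the metathesis can only give the seven-membered ring.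

Bond C9–C11, joining the fragments. Ketone 19 is cut to lactone 9 and iodide 15 (through 17 and 18). The junction is placed here and not at C9–C10, because C10 is quaternary and the remote C13 centre cannot control its configuration in an intermolecular bond formation. Both fragments are therefore made enantiopure first and joined at a carbonyl carbon. A lactone is chosen because it has no α-hydrogen and takes exactly one organolithium.

Ring A fragment. Lactone 9 is traced to (+)-sclareolide 1, which already holds C5 and C10 in the required absolute and relative configuration and the C5–C6–C7 chain. Forward, ring B of 1 is cut at C9–C11 and C8–C9, and C8 is excised by oxygen insertion (3, 5, 6, 7). Building ring A from a monocyclic ketone was rejected because the C5/C10 trans relationship has no reliable bias outside a decalin.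

C13 fragment. Iodide 15 comes from (S)-linalool 10, whose carbinol carbon is C13 with the right configuration. Linalool has one carbon too many between C13 and the junction, so the prenyl terminus is cut by ozonolysis and one further carbon is removed by decarboxylative iodination (11, 12, 13).

## Alternatives that were turned down

Alternative 1: Radical bicyclisation onto a cyclobutene ester. The cuts are C4–C5 and C9–C10: open-chain polyene A1 would be converted into tricycle A2 by hydrogen-atom transfer to its terminal trisubstituted alkene, 6-endo attack of the C4 radical on C5 and 6-exo attack of the C10 radical on the β-carbon (C9) of the cyclobutene ester.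
- For it: two rings, two C–C bonds and the C9/C10 quaternary pair in one step, and ring A needs no chiral-pool degradation. On bonds per step and on the origin of ring A it is stronger than the chosen route.
- Against it: the enantiopure cyclobutene with quaternary C8 must exist before the cascade, so the four-membered ring problem is only moved upstream. The last radical step joins a tertiary radical to a fully substituted alkene carbon. Four new centres (C5, C9, C10, C14) are steered only by C7/C8. A2 still lacks the cyclopentane and the C13 carbinol.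
- Comparison: the chosen route pays more steps for ring A but forms both small rings at once, with C13 already in place.

Alternative 2: Enone–alkene photocycloaddition. The cuts are C8–C9 and C14–C15: irradiation of cyclopentenone A3, with its tethered isopropenyl ketone, would give tetracycle A4 by [2+2] addition, closing ring B and the cyclobutane together.
- For it: A4 already carries the C6 acetate and C7 ketone and both quaternary centres C8 and C9. In steps after the key step and in making C8–C9 directly it is stronger than the chosen route.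
- Against it: A3 holds two enone chromophores and an α-acetoxy ketone, so excitation is not selective and α-cleavage competes. The four-atom tether must give the fused and not the crossed adduct. The face of addition relative to C10 and C13 is open. The extra C11 ketone next to quaternary C9 must then be removed in the presence of the base-sensitive acetoxy ketone.
- Comparison: the chosen route has a single chromophore in its photosubstrate, no surplus carbonyl, and sets C8 afterwards with a tether instead of in an intermolecular-like encounter.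

Alternative 3: Nitrogen extrusion from a cyclic diazene. The cut is C8–C9: photolysis or thermolysis of tetrahydropyridazine A5 would expel N2 and the 1,4-diradical would close to cyclobutane A6.
- For it: radical-pair collapse is a good way to join two quaternary carbons, and the rest of the skeleton can be assembled first by polar chemistry. On forging C8–C9 late it is at least as strong.
- Against it: A5 needs two C–N bonds at fully substituted carbons, for which there is no short entry. The diradical can cleave C14–C15 to two alkenes or disproportionate. C8 is a free radical centre during the step, so its configuration is not secured. A6 still has ring B open, with two one-carbon arms to be joined and oxidised.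
- Comparison: the chosen closure is closed-shell, stereospecific for the ring fusion and has no fragmentation channel; its price is the face selectivity at C13.

Key step: step 16

## Route

Step 1
Reactants: 1 (+)-sclareolide
Product: 3 9(11)-dehydrosclareolide (butenolide), via 11-(phenylselanyl)sclareolide 2 (not isolated)
Conditions: LiN(i-Pr)2, THF, −78 °C; PhSeBr, −78 → 0 °C; then 30% H2O2, pyridine, CH2Cl2, 0 °C → rt
Reagents that add atoms: none
Why: α-Selenenylation of the lactone enolate occurs on the face away from C10, cis to H9, and selenoxide syn-elimination can only remove H9, which places the double bond between C9 and C11; C5, C8 and C10 are untouched.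

Step 2
Reactants: 3 9(11)-dehydrosclareolide
Product: 5 (2R,4aS,8aS)-2-hydroxy-2,5,5,8a-tetramethyloctahydronaphthalen-1(2H)-one, via keto glyoxylate 4 (not isolated)
Conditions: O3, CH2Cl2–MeOH, −78 °C; Me2S; then K2CO3 (cat.), MeOH, 0 °C
Reagents that add atoms: ozone, [O-][O+]=O
Why: Ozonolysis cleaves the only C=C bond, making C9 a ketone and leaving C11–C12 as a glyoxylate on the C8 oxygen, which mild methanolysis removes to give the tertiary α-ketol.

Step 3
Reactants: 5 α-ketol
Product: 6 methyl (1S,2S)-1,3,3-trimethyl-2-(3-oxobutyl)cyclohexane-1-carboxylate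
Conditions: Pb(OAc)4, MeOH–PhH (1:1), 0 °C → rt
Reagents that add atoms: methanol, CO
Why: Lead tetraacetate cleaves the α-hydroxy ketone between C8 and C9 through its methanol hemiketal (glycol-type cleavage), giving the C9 methyl ester on quaternary C10 and a methyl ketone at C8; ring B is open and C5/C10 keep their configuration.

Step 4
Reactants: 6 keto ester
Product: 7 methyl (1S,2S)-2-(2-acetoxyethyl)-1,3,3-trimethylcyclohexane-1-carboxylate
Conditions: (CF3CO)2O, H2O2·urea, Na2HPO4, CH2Cl2, 0 °C → rt
Reagents that add atoms: trifluoroperacetic acid (formed from trifluoroacetic anhydride and H2O2·urea), OOC(=O)C(F)(F)F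
Why: Baeyer–Villiger oxidation in which the primary carbon C7 migrates in preference to methyl, so C8 and its methyl leave the chain as an acetate and C7 becomes oxygen-bound; the hindered ester is inert to the peracid.

Step 5
Reactants: 7 acetoxy ester
Product: 9 (4aS,8aS)-5,5,8a-trimethyloctahydro-1H-isochromen-1-one, via hydroxy ester 8 (not isolated)
Conditions: K2CO3, MeOH, rt; then p-TsOH·H2O (cat.), PhMe, reflux
Reagents that add atoms: none
Why: Methanolysis frees the primary alcohol and acid-catalysed transesterification closes the strain-free trans-fused δ-lactone, which ties C7 and C9 into one ring that will accept exactly one organolithium.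

Step 6
Reactants: 10 (S)-linalool
Product: 11 triethyl{[(3S)-3,7-dimethylocta-1,6-dien-3-yl]oxy}silane
Conditions: Et3SiOTf, 2,6-lutidine, CH2Cl2, −78 → 0 °C
Reagents that add atoms: triethylsilyl trifluoromethanesulfonate, CC[Si](CC)(CC)OS(=O)(=O)C(F)(F)F
Why: A silyl triflate with a hindered pyridine base silylates the tertiary allylic alcohol without ionisation; the stereocentre (future C13) is not involved.

Step 7
Reactants: 11 linalool triethylsilyl ether
Product: 12 (4S)-4-methyl-4-[(triethylsilyl)oxy]hex-5-enal
Conditions: O3, CH2Cl2–MeOH, pyridine, Sudan Red 7B, −78 °C; then Me2S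
Reagents that add atoms: ozone, [O-][O+]=O
Why: Selective ozonolysis: the electron-rich trisubstituted alkene reacts far faster than the vinyl group next to a quaternary carbon, and the dye marks the end point.

Step 8
Reactants: 12 aldehyde
Product: 13 (4S)-4-methyl-4-[(triethylsilyl)oxy]hex-5-enoic acid
Conditions: NaClO2, NaH2PO4, 2-methylbut-2-ene, t-BuOH–H2O, 0 °C → rt
Reagents that add atoms: sodium chlorite, [Na+].[O-]Cl=O
Why: Pinnick oxidation under buffered conditions leaves the silyl ether and the vinyl group untouched.

Step 9
Reactants: 13 acid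
Product: 15 triethyl{[(3S)-5-iodo-3-methylpent-1-en-3-yl]oxy}silane, via thiohydroxamate ester 14 (not isolated)
Conditions: N-hydroxypyridine-2-thione, DCC, DMAP (cat.), CH2Cl2, 0 °C, dark; then CHI3, PhH, hν (tungsten lamp), rt
Reagents that add atoms: iodoform, IC(I)I
Why: Barton decarboxylation: the ester fragments to a primary radical that abstracts iodine from iodoform, which removes the one carbon linalool has in excess; cyclisation of this radical onto the vinyl group would be 4-exo and does not compete.

Step 10
Reactants: 15 iodide; 9 lactone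
Product: 17 (4S)-1-[(1S,2S)-2-(2-hydroxyethyl)-1,3,3-trimethylcyclohexyl]-4-methyl-4-[(triethylsilyl)oxy]hex-5-en-1-one, via alkyllithium 16 (not isolated)
Conditions: t-BuLi (2.1 equiv), Et2O–pentane, −78 °C; then 9, THF, −78 → −40 °C; aq. NH4Cl
Reagents that add atoms: none
Why: Iodine–lithium exchange gives a primary alkyllithium that adds once to the lactone, which has no α-hydrogen; the lithium lactolate survives until the quench, so the C9–C11 bond forms without over-addition (organolithium addition to a lactone).

Step 11
Reactants: 17 hydroxy ketone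
Product: 18 2-[(1S,2S)-2,6,6-trimethyl-2-{(4S)-4-methyl-4-[(triethylsilyl)oxy]hex-5-enoyl}cyclohexyl]acetaldehyde
Conditions: Dess–Martin periodinane, NaHCO3, CH2Cl2, 0 °C → rt
Reagents that add atoms: none
Why: Dess–Martin oxidation of the primary alcohol (drawn from the open hydroxy ketone form) under buffered neutral conditions, which avoids an aldol reaction between C11 and C7.

Step 12
Reactants: 18 keto aldehyde
Product: 19 (4S)-1-[(1S,2S)-2-(2,2-dimethoxyethyl)-1,3,3-trimethylcyclohexyl]-4-methyl-4-[(triethylsilyl)oxy]hex-5-en-1-one
Conditions: HC(OMe)3, MeOH, pyridinium p-toluenesulfonate (cat.), 0 °C → rt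
Reagents that add atoms: trimethyl orthoformate, COC(OC)OC
Why: The unhindered aldehyde forms its dimethyl acetal under mild acid catalysis, while the ketone next to quaternary C10 does not react and the tertiary silyl ether tolerates the weak acid at low temperature.

Step 13
Reactants: 19 keto acetal; 20 crotyl bromide
Product: 22 (7S)-4-[(1S,2S)-2-(2,2-dimethoxyethyl)-1,3,3-trimethylcyclohexyl]-3,7-dimethyl-7-[(triethylsilyl)oxy]nona-1,8-dien-4-ol, via but-2-enylmagnesium bromide 21 (not isolated)
Conditions: Mg, Et2O, 0 °C; then 19, THF, −78 → 0 °C; aq. NH4Cl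
Reagents that add atoms: none
Why: The allylic Grignard reagent adds through a six-membered SE2′ transition state even to this hindered ketone and gives the branched adduct, forming C8–C9 with the C8 methyl and the C15 vinyl group in place; the two new centres form as a mixture and are both removed in step 15.

Step 14
Reactants: 22 diene alcohol
Product: 23 (5S)-1-[(1S,2S)-2-(2,2-dimethoxyethyl)-1,3,3-trimethylcyclohexyl]-2,5-dimethyl-5-[(triethylsilyl)oxy]cyclohept-3-en-1-ol
Conditions: second-generation Grubbs catalyst (H2IMes)(PCy3)Cl2Ru=CHPh (5–10 mol %), CH2Cl2, 40 °C, 0.005 M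
Reagents that add atoms: none
Why: Ring-closing metathesis between the two monosubstituted alkenes can give only the seven-membered ring with a cis C14=C15 bond, and loss of ethylene drives it.

Step 15
Reactants: 23 cycloheptenol
Product: 24 triethyl({(1S)-5-[(1S,2S)-2-(2,2-dimethoxyethyl)-1,3,3-trimethylcyclohexyl]-1,4-dimethylcyclohepta-2,4-dien-1-yl}oxy)silane
Conditions: Burgess reagent (MeO2CN–SO2NEt3 inner salt), PhH, 50 °C; chromatography on Et3N-treated silica
Reagents that add atoms: none
Why: Burgess dehydration of the tertiary alcohol through its sulfamate ion pair; loss of the allylic hydrogen on C8 gives the conjugated, fully substituted C8=C9 bond in preference to the isolated C9=C11 alkene, and the ring fixes the geometry; the product is kept below about 60 °C and away from acid to avoid [1,5]-hydrogen shifts and ionisation at C13.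

Step 16
Reactants: 24 cycloheptadiene
Product: 25 triethyl({(1R,4S,5S)-1-[(1S,2S)-2-(2,2-dimethoxyethyl)-1,3,3-trimethylcyclohexyl]-4,7-dimethylbicyclo[3.2.0]hept-6-en-4-yl}oxy)silane
Conditions: hν (254 nm, low-pressure Hg lamp, quartz), degassed pentane, 0.005 M, 0 °C
Reagents that add atoms: none
Why: Direct excitation of the diene leads to the photochemically allowed disrotatory 4π electrocyclisation between C9 and C14, the known conversion of cyclohepta-1,3-dienes into bicyclo[3.2.0]hept-6-enes. The new C9–C14 bond closes the cyclobutene (C8=C15 stays as its double bond) and, being transannular in the seven-membered ring, turns that ring into the cyclopentane C9–C11–C12–C13–C14 in the same event. Disrotation inside a ring can only give the cis fusion, so C9 and C14 are set together. Their configuration relative to C13 depends on the face on which the cyclobutene forms; needed is the isomer with the cyclobutene anti to the silyloxy group and syn to the C13 methyl. The substrate should secure this through its ground-state conformation, since excited conformers do not interconvert before closure: the allylic C13–O bond prefers the pseudoaxial position (overlap with the C14=C15 π system, and oxygen is smaller than methyl at that carbon), which tilts the C11–C12–C13 bridge to one face, and least-motion disrotation continues this tilt, leaving oxygen on the convex face and methyl under the four-membered ring. C9 becomes quaternary in a unimolecular step that does not feel the neighbouring quaternary C10. The product does not absorb at 254 nm and is stable to further irradiation.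

Step 17
Reactants: 25 bicycloheptene acetal
Product: 26 2-[(1S,2S)-2-{(1R,4S,5S)-4,7-dimethyl-4-[(triethylsilyl)oxy]bicyclo[3.2.0]hept-6-en-1-yl}-2,6,6-trimethylcyclohexyl]acetaldehyde
Conditions: pyridinium p-toluenesulfonate (cat.), acetone–H2O (10:1), 40 °C
Reagents that add atoms: water, O
Why: Mild acid-catalysed acetal hydrolysis frees the C7 aldehyde; the tertiary silyl ether and the trisubstituted cyclobutene tolerate the weak acid.

Step 18
Reactants: 26 aldehyde
Product: 27 13-(triethylsilyloxy)-8,15:9,14-dicyclolabdan-7-ol
Conditions: Fe(acac)3 (1 equiv), PhSiH3 (2.5 equiv), EtOH–(CH2OH)2 (5:1), 60 °C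
Reagents that add atoms: none
Why: Hydrogen-atom transfer from the iron hydride to the strained cyclobutene puts hydrogen on C15 and a tertiary radical on C8, which adds 6-exo to the aldehyde carbon (reductive alkene–carbonyl radical cyclisation); the tether from C10 reaches C8 only on the face cis to C10, which closes ring B and sets C8 with its methyl β, and the C7 configuration is immaterial.

Step 19
Reactants: 27 alcohol
Product: 28 13-(triethylsilyloxy)-8,15:9,14-dicyclolabdan-7-one
Conditions: Dess–Martin periodinane, NaHCO3, CH2Cl2, rt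
Reagents that add atoms: none
Why: Dess–Martin oxidation of the hindered secondary alcohol gives the ketone without any cationic intermediate next to the cyclobutane.

Step 20
Reactants: 28 ketone
Product: 30 (6R)-6-acetoxy-13-(triethylsilyloxy)-8,15:9,14-dicyclolabdan-7-one, via trimethylsilyl enol ether 29 (not isolated)
Conditions: LiN(SiMe3)2, Me3SiCl, THF, −78 °C; then Pb(OAc)4, CH2Cl2, 0 °C
Reagents that add atoms: lead tetraacetate, CC(=O)O[Pb](OC(C)=O)(OC(C)=O)OC(C)=O
Why: The ketone can enolise only toward C6 (C8 is quaternary), and the silyl enol ether reacts with lead tetraacetate to give the α-acetoxy ketone (Rubottom-type acetoxylation), the acetate expected on the more open α face; this configuration is not the final one, and either epimer serves in step 21.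

Step 21
Reactants: 30 α-acetoxy ketone
Product: 31 6-acetoxy-7-(trimethylsilyloxy)-13-(triethylsilyloxy)-8,15:9,14-dicyclolabd-6-ene
Conditions: Me3SiOTf, Et3N, CH2Cl2, 0 °C → rt
Reagents that add atoms: trimethylsilyl trifluoromethanesulfonate, C[Si](C)(C)OS(=O)(=O)C(F)(F)F
Why: Soft enolisation removes the only α-hydrogen (H6) and gives the fully substituted enol ether without a free enolate, so the acetyl group cannot migrate.

Step 22
Reactants: 31 acetoxy silyl enol ether
Product: 33 target CNP0330581.1, via silyl-protected 6β-acetate 32 (not isolated)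
Conditions: CF3CO2H (1.2 equiv), CH2Cl2, −78 °C; then 48% aq. HF, MeCN, 0 °C
Reagents that add atoms: none
Why: Irreversible C-protonation of the silyl enol ether at low temperature should occur on the α face, which is free of the C4, C8 and C10 methyl groups, and so places the acetoxy group β (kinetic protonation to the more hindered epimer, 6S); aqueous HF then cleaves the tertiary silyl ether without base, so C6 does not equilibrate.

## Compound list

1 | (+)-sclareolide, (3aR,5aS,9aS,9bR)-3a,6,6,9a-tetramethyldecahydronaphtho[2,1-b]furan-2(1H)-one | C[C@]12CCCC([C@@H]1CC[C@@]3([C@@H]2CC(=O)O3)C)(C)C | starting material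
2 | 11-(phenylselanyl)sclareolide (selenium on C11 cis to H9) | C[C@]12CCCC([C@@H]1CC[C@@]3([C@@H]2[C@H]([Se]c4ccccc4)C(=O)O3)C)(C)C | intermediate
3 | 9(11)-dehydrosclareolide (butenolide with C9=C11; C5, C8, C10 as in 1) | C[C@]12CCCC([C@@H]1CC[C@@]3(C2=CC(=O)O3)C)(C)C | intermediate
4 | (2R,4aS,8aS)-2,5,5,8a-tetramethyl-1-oxodecahydronaphthalen-2-yl oxoacetate | C[C@]12CCCC(C)(C)[C@@H]1CC[C@@](C)(OC(=O)C=O)C2=O | intermediate
5 | (2R,4aS,8aS)-2-hydroxy-2,5,5,8a-tetramethyloctahydronaphthalen-1(2H)-one | C[C@]12CCCC(C)(C)[C@@H]1CC[C@@](C)(O)C2=O | intermediate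
6 | methyl (1S,2S)-1,3,3-trimethyl-2-(3-oxobutyl)cyclohexane-1-carboxylate | C[C@]1(C(=O)OC)CCCC(C)(C)[C@@H]1CCC(C)=O | intermediate
7 | methyl (1S,2S)-2-(2-acetoxyethyl)-1,3,3-trimethylcyclohexane-1-carboxylate | C[C@]1(C(=O)OC)CCCC(C)(C)[C@@H]1CCOC(C)=O | intermediate
8 | methyl (1S,2S)-2-(2-hydroxyethyl)-1,3,3-trimethylcyclohexane-1-carboxylate | C[C@]1(C(=O)OC)CCCC(C)(C)[C@@H]1CCO | intermediate
9 | (4aS,8aS)-5,5,8a-trimethyloctahydro-1H-isochromen-1-one (trans-fused lactone, carbonyl = C9, ring oxygen on C7) | C[C@]12CCCC(C)(C)[C@@H]1CCOC2=O | intermediate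
10 | (S)-linalool, (3S)-3,7-dimethylocta-1,6-dien-3-ol | C=C[C@@](C)(O)CCC=C(C)C | starting material
11 | triethyl{[(3S)-3,7-dimethylocta-1,6-dien-3-yl]oxy}silane | C=C[C@@](C)(O[Si](CC)(CC)CC)CCC=C(C)C | intermediate
12 | (4S)-4-methyl-4-[(triethylsilyl)oxy]hex-5-enal | C=C[C@@](C)(O[Si](CC)(CC)CC)CCC=O | intermediate
13 | (4S)-4-methyl-4-[(triethylsilyl)oxy]hex-5-enoic acid | C=C[C@@](C)(O[Si](CC)(CC)CC)CCC(=O)O | intermediate
14 | 2-thioxopyridin-1(2H)-yl (4S)-4-methyl-4-[(triethylsilyl)oxy]hex-5-enoate | C=C[C@@](C)(O[Si](CC)(CC)CC)CCC(=O)On1ccccc1=S | intermediate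
15 | triethyl{[(3S)-5-iodo-3-methylpent-1-en-3-yl]oxy}silane | C=C[C@@](C)(O[Si](CC)(CC)CC)CCI | intermediate
16 | [(3S)-3-methyl-3-(triethylsilyloxy)pent-4-en-1-yl]lithium | C=C[C@@](C)(O[Si](CC)(CC)CC)CC[Li] | intermediate
17 | (4S)-1-[(1S,2S)-2-(2-hydroxyethyl)-1,3,3-trimethylcyclohexyl]-4-methyl-4-[(triethylsilyl)oxy]hex-5-en-1-one (in equilibrium with its cyclic hemiketal) | C[C@]1(C(=O)CC[C@](C)(O[Si](CC)(CC)CC)C=C)CCCC(C)(C)[C@@H]1CCO | intermediate
18 | 2-[(1S,2S)-2,6,6-trimethyl-2-{(4S)-4-methyl-4-[(triethylsilyl)oxy]hex-5-enoyl}cyclohexyl]acetaldehyde | C[C@]1(C(=O)CC[C@](C)(O[Si](CC)(CC)CC)C=C)CCCC(C)(C)[C@@H]1CC=O | intermediate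
19 | (4S)-1-[(1S,2S)-2-(2,2-dimethoxyethyl)-1,3,3-trimethylcyclohexyl]-4-methyl-4-[(triethylsilyl)oxy]hex-5-en-1-one | C[C@]1(C(=O)CC[C@](C)(O[Si](CC)(CC)CC)C=C)CCCC(C)(C)[C@@H]1CC(OC)OC | intermediate
20 | crotyl bromide, (E)-1-bromobut-2-ene | C/C=C/CBr | starting material
21 | but-2-enylmagnesium bromide | C/C=C/C[Mg]Br | intermediate
22 | (7S)-4-[(1S,2S)-2-(2,2-dimethoxyethyl)-1,3,3-trimethylcyclohexyl]-3,7-dimethyl-7-[(triethylsilyl)oxy]nona-1,8-dien-4-ol (epimers at chain C3 and C4, i.e. C8 and C9) | C[C@]1(C(O)(C(C)C=C)CC[C@](C)(O[Si](CC)(CC)CC)C=C)CCCC(C)(C)[C@@H]1CC(OC)OC | intermediate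
23 | (5S)-1-[(1S,2S)-2-(2,2-dimethoxyethyl)-1,3,3-trimethylcyclohexyl]-2,5-dimethyl-5-[(triethylsilyl)oxy]cyclohept-3-en-1-ol (epimers at ring C1 and C2) | C[C@]1(C2(O)CC[C@](C)(O[Si](CC)(CC)CC)C=CC2C)CCCC(C)(C)[C@@H]1CC(OC)OC | intermediate
24 | triethyl({(1S)-5-[(1S,2S)-2-(2,2-dimethoxyethyl)-1,3,3-trimethylcyclohexyl]-1,4-dimethylcyclohepta-2,4-dien-1-yl}oxy)silane | COC(OC)C[C@H]1C(C)(C)CCC[C@]1(C)C1=C(C)C=C[C@@](C)(O[Si](CC)(CC)CC)CC1 | intermediate
25 | triethyl({(1R,4S,5S)-1-[(1S,2S)-2-(2,2-dimethoxyethyl)-1,3,3-trimethylcyclohexyl]-4,7-dimethylbicyclo[3.2.0]hept-6-en-4-yl}oxy)silane (cyclobutene anti to the silyloxy group) | COC(OC)C[C@H]1C(C)(C)CCC[C@]1(C)[C@]12CC[C@](C)(O[Si](CC)(CC)CC)[C@H]1C=C2C | intermediate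
26 | 2-[(1S,2S)-2-{(1R,4S,5S)-4,7-dimethyl-4-[(triethylsilyl)oxy]bicyclo[3.2.0]hept-6-en-1-yl}-2,6,6-trimethylcyclohexyl]acetaldehyde | O=CC[C@H]1C(C)(C)CCC[C@]1(C)[C@]12CC[C@](C)(O[Si](CC)(CC)CC)[C@H]1C=C2C | intermediate
27 | (5S,8S,9S,10S,13S,14S)-13-(triethylsilyloxy)-8,15:9,14-dicyclolabdan-7-ol (C7 epimers) | C1C(O)[C@@]2(C)C[C@H]3[C@@]2(CC[C@]3(C)O[Si](CC)(CC)CC)[C@@]2(C)CCCC(C)(C)[C@H]12 | intermediate
28 | (5S,8S,9S,10S,13S,14S)-13-(triethylsilyloxy)-8,15:9,14-dicyclolabdan-7-one | C1C(=O)[C@@]2(C)C[C@H]3[C@@]2(CC[C@]3(C)O[Si](CC)(CC)CC)[C@@]2(C)CCCC(C)(C)[C@H]12 | intermediate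
29 | 7-(trimethylsilyloxy)-13-(triethylsilyloxy)-8,15:9,14-dicyclolabd-6-ene | C1=C(O[Si](C)(C)C)[C@@]2(C)C[C@H]3[C@@]2(CC[C@]3(C)O[Si](CC)(CC)CC)[C@@]2(C)CCCC(C)(C)[C@H]12 | intermediate
30 | (6R)-6-acetoxy-13-(triethylsilyloxy)-8,15:9,14-dicyclolabdan-7-one (6α-acetate; may contain the 6β epimer) | CC(=O)O[C@H]1C(=O)[C@@]2(C)C[C@H]3[C@@]2(CC[C@]3(C)O[Si](CC)(CC)CC)[C@@]2(C)CCCC(C)(C)[C@H]12 | intermediate
31 | 6-acetoxy-7-(trimethylsilyloxy)-13-(triethylsilyloxy)-8,15:9,14-dicyclolabd-6-ene | CC(=O)OC1=C(O[Si](C)(C)C)[C@@]2(C)C[C@H]3[C@@]2(CC[C@]3(C)O[Si](CC)(CC)CC)[C@@]2(C)CCCC(C)(C)[C@H]12 | intermediate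
32 | (6S)-6-acetoxy-13-(triethylsilyloxy)-8,15:9,14-dicyclolabdan-7-one (6β-acetate) | CC(=O)O[C@@H]1C(=O)[C@@]2(C)C[C@H]3[C@@]2(CC[C@]3(C)O[Si](CC)(CC)CC)[C@@]2(C)CCCC(C)(C)[C@H]12 | intermediate
33 | CNP0330581.1, (5S,6S,8S,9S,10S,13S,14S)-6-acetoxy-13-hydroxy-8,15:9,14-dicyclolabdan-7-one | CC(=O)O[C@@H]1C(=O)[C@@]2(C)C[C@H]3[C@@]2(CC[C@]3(C)O)[C@@]2(C)CCCC(C)(C)[C@H]12 | target

## Step count and least certain steps

Total: 22 steps. Longest linear sequence: 18 steps (steps 1–5 and 10–22); the linalool branch (steps 6–9) joins at step 10.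

Step 16 (key step). Most likely failure: closure on the wrong face of the diene, because the two ring conformers (C13–O pseudoaxial or pseudoequatorial) may be close in energy and the bulky substituent on C9 may twist the chromophore; photochemical hydrogen shifts could also compete. Fallback: make the same bond in two stages instead of one excited-state step. Triplet sensitisation (xanthone or acetophenone, λ > 300 nm, −40 °C) twists the disubstituted C14=C15 bond of 24 to the strained E,Z-diene F1, which then closes thermally, in the ground state and in the conrotatory sense, to the cis-fused bicycle 25. The face is then decided by which helical form of the E,Z-diene the C13 centre allows, not by the excited-state surface. It sets out from 24 and comes back at 25.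

Step 15. Most likely failure: elimination toward C11 instead of C8 (both epimers of 23 are present and only one has H8 syn to the leaving group), or a 1,2-shift from C10 if the tertiary centre ionises fully. Fallback: place the double bond by an enol triflate instead of an elimination. From ketone 19, van Leusen reductive cyanation (TosMIC, t-BuOK, DME–EtOH) gives the nitrile F2. Vinyllithium followed by mild hydrolysis of the ketimine (aqueous citric acid, 0 °C) gives the vinyl ketone F3. Ring-closing metathesis with the same ruthenium catalyst gives the cycloheptenone F4, whose only enolisable hydrogen is the one on C9, since C13 carries none. KN(SiMe3)2 and PhNTf2 therefore give the dienyl triflate F5 with the double bond fixed between C9 and C8, and Me2CuLi replaces the triflate by methyl. It sets out from 19 and comes back at 24.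

Step 14. Most likely failure: slow loading of the ruthenium carbene on both hindered vinyl groups (one next to the quaternary silyloxy carbon, one next to a branched carbon), leading to oligomers or no reaction. Fallback: use hydroxyl assistance. Bu4NF removes the silyl group of 22 to give the diol F6, whose free tertiary allylic hydroxyl speeds carbene loading; metathesis gives the cycloheptenediol F7, and Et3SiOTf/2,6-lutidine at −78 °C silylates the less hindered C13 hydroxyl. It sets out from 22 and comes back at 23.

Step 18. Most likely failure: plain reduction of the cyclobutene, or reversal of the radical addition to the aldehyde (β-scission of the alkoxy radical) before it is reduced. Fallback: change the acceptor to a nitrile, whose adduct does not revert. From 26, NH2OH·HCl/NaOAc gives the oxime F8, and 1,1′-carbonyldiimidazole dehydrates it to the nitrile F9. Under the same Fe(acac)3/PhSiH3 conditions the C8 radical adds 6-exo to the nitrile carbon, and the resulting imine F10 hydrolyses on work-up to the ketone. It sets out from 26 and comes back at 28, so step 19 is not needed.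

Step 22 (with step 21). Most likely failure: protonation without face preference, or failure of the soft enolisation at the shielded H6, leaving the 6α-acetate. Fallback: set C6 by hydride instead of proton. From 30, K2CO3/MeOH gives the 6α-hydroxy ketone F11; Dess–Martin periodinane gives the 6,7-dione F12, which is used at once because it can enolise toward C5. NaBH4/CeCl3 in MeOH at −78 °C attacks the less hindered C6 carbonyl from the α face and gives the 6β-hydroxy ketone F13, and Ac2O/DMAP gives 32. It sets out from 30 and comes back at 32, which is desilylated with aqueous HF as in step 22.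

## Further compounds

F1 | step 16 | (2E,4Z)-isomer of 24 (trans C14=C15 bond, transient) | COC(OC)C[C@H]1C(C)(C)CCC[C@]1(C)C1=C(C)/C=C/[C@@](C)(O[Si](CC)(CC)CC)CC1
F2 | step 15 | (5S)-2-[(1S,2S)-2-(2,2-dimethoxyethyl)-1,3,3-trimethylcyclohexyl]-5-methyl-5-[(triethylsilyl)oxy]hept-6-enenitrile (C2 epimers) | C[C@]1(C(C#N)CC[C@](C)(O[Si](CC)(CC)CC)C=C)CCCC(C)(C)[C@@H]1CC(OC)OC
F3 | step 15 | (7S)-4-[(1S,2S)-2-(2,2-dimethoxyethyl)-1,3,3-trimethylcyclohexyl]-7-methyl-7-[(triethylsilyl)oxy]nona-1,8-dien-3-one (C4 epimers) | C[C@]1(C(C(=O)C=C)CC[C@](C)(O[Si](CC)(CC)CC)C=C)CCCC(C)(C)[C@@H]1CC(OC)OC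
F4 | step 15 | (4S)-7-[(1S,2S)-2-(2,2-dimethoxyethyl)-1,3,3-trimethylcyclohexyl]-4-methyl-4-[(triethylsilyl)oxy]cyclohept-2-en-1-one (C7 epimers) | C[C@]1(C2CC[C@](C)(O[Si](CC)(CC)CC)C=CC2=O)CCCC(C)(C)[C@@H]1CC(OC)OC
F5 | step 15 | (3S)-7-[(1S,2S)-2-(2,2-dimethoxyethyl)-1,3,3-trimethylcyclohexyl]-3-methyl-3-[(triethylsilyl)oxy]cyclohepta-1,6-dien-1-yl trifluoromethanesulfonate | C[C@]1(C2=C(OS(=O)(=O)C(F)(F)F)C=C[C@@](C)(O[Si](CC)(CC)CC)CC2)CCCC(C)(C)[C@@H]1CC(OC)OC
F6 | step 14 | (3S)-6-[(1S,2S)-2-(2,2-dimethoxyethyl)-1,3,3-trimethylcyclohexyl]-3,7-dimethylnona-1,8-diene-3,6-diol (epimers at C6 and C7) | C[C@]1(C(O)(C(C)C=C)CC[C@](C)(O)C=C)CCCC(C)(C)[C@@H]1CC(OC)OC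
F7 | step 14 | (4S)-1-[(1S,2S)-2-(2,2-dimethoxyethyl)-1,3,3-trimethylcyclohexyl]-4,7-dimethylcyclohept-5-ene-1,4-diol (epimers at C1 and C7) | C[C@]1(C2(O)CC[C@](C)(O)C=CC2C)CCCC(C)(C)[C@@H]1CC(OC)OC
F8 | step 18 | oxime of aldehyde 26 | ON=CC[C@H]1C(C)(C)CCC[C@]1(C)[C@]12CC[C@](C)(O[Si](CC)(CC)CC)[C@H]1C=C2C
F9 | step 18 | 2-[(1S,2S)-2-{(1R,4S,5S)-4,7-dimethyl-4-[(triethylsilyl)oxy]bicyclo[3.2.0]hept-6-en-1-yl}-2,6,6-trimethylcyclohexyl]acetonitrile | N#CC[C@H]1C(C)(C)CCC[C@]1(C)[C@]12CC[C@](C)(O[Si](CC)(CC)CC)[C@H]1C=C2C
F10 | step 18 | 7-imine of ketone 28 | C1C(=N)[C@@]2(C)C[C@H]3[C@@]2(CC[C@]3(C)O[Si](CC)(CC)CC)[C@@]2(C)CCCC(C)(C)[C@H]12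
F11 | step 22 | (6R)-6-hydroxy-13-(triethylsilyloxy)-8,15:9,14-dicyclolabdan-7-one | O[C@H]1C(=O)[C@@]2(C)C[C@H]3[C@@]2(CC[C@]3(C)O[Si](CC)(CC)CC)[C@@]2(C)CCCC(C)(C)[C@H]12
F12 | step 22 | 13-(triethylsilyloxy)-8,15:9,14-dicyclolabdane-6,7-dione | O=C1C(=O)[C@@]2(C)C[C@H]3[C@@]2(CC[C@]3(C)O[Si](CC)(CC)CC)[C@@]2(C)CCCC(C)(C)[C@H]12
F13 | step 22 | (6S)-6-hydroxy-13-(triethylsilyloxy)-8,15:9,14-dicyclolabdan-7-one | O[C@@H]1C(=O)[C@@]2(C)C[C@H]3[C@@]2(CC[C@]3(C)O[Si](CC)(CC)CC)[C@@]2(C)CCCC(C)(C)[C@H]12
A1 | alternative 1 | methyl 2-[2-(tert-butyldimethylsilyloxy)ethyl]-3-methyl-3-[(3E)-1-(tert-butyldimethylsilyloxy)-4,8-dimethylnona-3,7-dienyl]cyclobut-1-ene-1-carboxylate (cascade substrate) | CC(C)=CCC/C(C)=C/C[C@@H](O[Si](C)(C)C(C)(C)C)[C@@]1(C)CC(C(=O)OC)=C1CCO[Si](C)(C)C(C)(C)C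
A2 | alternative 1 | tricycle of rings A and B with the cyclobutane (C7 and C12 silyl ethers, C14 methyl ester) | C1[C@@H](O[Si](C)(C)C(C)(C)C)[C@@]2(C)C[C@H](C(=O)OC)[C@@]2(CCO[Si](C)(C)C(C)(C)C)[C@@]2(C)CCCC(C)(C)[C@H]12
A3 | alternative 2 | ring A carrying the 4-silyloxy-4-methylcyclopent-2-enone at C10 and the 1-acetoxy-3-methyl-2-oxobut-3-enyl chain at C5 (photosubstrate) | CC(=O)O[C@H](C(=O)C(C)=C)[C@H]1C(C)(C)CCC[C@]1(C)C1=C[C@@](C)(O[Si](C)(C)C(C)(C)C)CC1=O
A4 | alternative 2 | 11-oxo tetracycle with C13 tert-butyldimethylsilyl ether | CC(=O)O[C@@H]1C(=O)[C@@]2(C)C[C@H]3[C@@]2(C(=O)C[C@]3(C)O[Si](C)(C)C(C)(C)C)[C@@]2(C)CCCC(C)(C)[C@H]12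
A5 | alternative 3 | tetrahydropyridazine with N=N bridging C8 and C9 (diazene precursor) | C[C@]1(CO[Si](C)(C)C(C)(C)C)C[C@H]2[C@@](N=N1)(CC[C@]2(C)O[Si](CC)(CC)CC)[C@@]1(C)CCCC(C)(C)[C@@H]1CO[Si](C)(C)C(C)(C)C
A6 | alternative 3 | ring A bicyclo[3.2.0]heptane tris(silyl ether) | C[C@]1(CO[Si](C)(C)C(C)(C)C)C[C@H]2[C@@]1(CC[C@]2(C)O[Si](CC)(CC)CC)[C@@]1(C)CCCC(C)(C)[C@@H]1CO[Si](C)(C)C(C)(C)C
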